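The dihydropyran ring is cut at C8a–O1 and C4–C4a, so that the chromane arises by inserting 3-(benzyloxy)benzyne into the benzylic C–O bond of a 2-aryl-4-methyloxetane. The step exploits that O1–C2–C3–C4 is a four-atom chain spanning the adjacent arene carbons C8a and C4a of the phenol ring, and that C4 bears the electron-rich 4,5-dimethoxynaphthalen-1-yl ring, which lets that C–O bond ionise. In one operation it closes the pyran ring, forms one C–O and one C–C bond and sets C4. The precursor is the (4R)-oxetane, either C2 epimer, whose methyl carbon becomes C2, together with a 3-benzyloxy silyl triflate.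

Key step: step 10

Remark: chromane numbering (O1, C2, C3, C4, C4a, C5–C8, C8a) is used for 19 and 20; the (S)-hydroxy ester is chosen because the oxetane is closed by SN2 at the methyl-bearing carbon, which inverts S to the R configuration needed at C2, and the benzylic carbon of 8 and 9 may be either epimer because step 10 resets it.

Step 1
Reactants: 1 1,8-dimethoxynaphthalene
Product: 2 4-bromo-1,8-dimethoxynaphthalene
Conditions: NBS (1.0 equiv), MeCN, 0 °C to rt
Reagents that add atoms: N-bromosuccinimide, O=C1CCC(=O)N1Br
Why: Electrophilic aromatic bromination: the methoxy group activates its para position C4, an α-carbon of the naphthalene, so one equivalent of NBS should brominate there once.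

Step 2
Reactants: 3 ethyl (S)-3-hydroxybutanoate
Product: 4 (S)-3-hydroxy-N-methoxy-N-methylbutanamide
Conditions: MeNHOMe·HCl, i-PrMgCl (4 equiv), THF, −20 to 0 °C
Reagents that add atoms: N,O-dimethylhydroxylamine hydrochloride, CNOC.Cl
Why: Weinreb amide formation by aminolysis of the ester with the chloromagnesium amide of N,O-dimethylhydroxylamine; the carbinol, carried as its magnesium alkoxide, is not touched, so C3 stays S.

Step 3
Reactants: 2 4-bromo-1,8-dimethoxynaphthalene; 4 (S)-3-hydroxy-N-methoxy-N-methylbutanamide
Product: 6 (S)-1-(4,5-dimethoxynaphthalen-1-yl)-3-hydroxybutan-1-one, via (4,5-dimethoxynaphthalen-1-yl)lithium 5 (not isolated)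
Conditions: 2, n-BuLi, THF, −78 °C; then 4 (pretreated with i-PrMgCl, 1.0 equiv, THF, −20 °C), −78 to 0 °C; aq. NH4Cl
Reagents that add atoms: none
Why: Bromine–lithium exchange followed by Weinreb ketone synthesis: the aryllithium adds once because the N-methoxy-chelated tetrahedral adduct persists until the quench, and C3 is not involved.

Step 4
Reactants: 6 (S)-1-(4,5-dimethoxynaphthalen-1-yl)-3-hydroxybutan-1-one
Product: 7 (S)-4-(4,5-dimethoxynaphthalen-1-yl)-4-oxobutan-2-yl 4-methylbenzenesulfonate
Conditions: TsCl, pyridine, CH2Cl2, 0 °C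
Reagents that add atoms: p-toluenesulfonyl chloride, Cc1ccc(cc1)S(=O)(=O)Cl
Why: Sulfonylation of the only hydroxyl group (the other oxygen is still a ketone, so the two oxygens cannot be confused); the C3–O bond is not broken, so the configuration stays S, and pyridine at 0 °C is too weak a base to start E1cB loss of the tosylate.

Step 5
Reactants: 7 (S)-4-(4,5-dimethoxynaphthalen-1-yl)-4-oxobutan-2-yl 4-methylbenzenesulfonate
Product: 8 (2S)-4-(4,5-dimethoxynaphthalen-1-yl)-4-hydroxybutan-2-yl 4-methylbenzenesulfonate (both C4 epimers)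
Conditions: NaBH4, CeCl3·7H2O, MeOH–THF, −40 °C; aq. NaHCO3
Reagents that add atoms: none
Why: Luche reduction delivers hydride to the aryl ketone under cold, nearly neutral conditions that leave the β-tosylate in place; the new carbinol carbon forms as both epimers, which is tolerated because that carbon is ionised and reset in step 10.

Step 6
Reactants: 8 (2S)-4-(4,5-dimethoxynaphthalen-1-yl)-4-hydroxybutan-2-yl 4-methylbenzenesulfonate
Product: 9 (4R)-2-(4,5-dimethoxynaphthalen-1-yl)-4-methyloxetane (both C2 epimers)
Conditions: KOt-Bu (1.2 equiv), THF, 0 °C to rt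
Reagents that add atoms: none
Why: Intramolecular Williamson ether synthesis (4-exo-tet SN2): the benzylic alkoxide displaces the secondary tosylate with inversion, which turns the S carbinol carbon into C4 of the oxetane with R configuration.

Step 7
Reactants: 10 3-(benzyloxy)phenol
Product: 11 3-(benzyloxy)phenyl isopropylcarbamate
Conditions: i-PrNCO, Et3N (cat.), CH2Cl2, rt
Reagents that add atoms: isopropyl isocyanate, CC(C)N=C=O
Why: Base-catalysed addition of the phenol to the isocyanate (carbamoylation) installs an N–H carbamate that directs ortho-lithiation strongly and can be removed later under mild base.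

Step 8
Reactants: 11 3-(benzyloxy)phenyl isopropylcarbamate
Product: 14 3-(benzyloxy)-2-(trimethylsilyl)phenyl isopropylcarbamate, via N-silyl carbamate 12 (not isolated), via ring-silylated N-silyl carbamate 13 (not isolated)
Conditions: TBSOTf, TMEDA, Et2O, 0 °C to rt; n-BuLi, TMEDA, −78 °C; TMSCl, −78 °C to rt; aq. NaHSO4
Reagents that add atoms: chlorotrimethylsilane, C[Si](C)(C)Cl
Why: Directed ortho-metalation: after in situ N-silylation the carbamate and the benzyloxy group together direct n-BuLi to the carbon between them, the aryllithium is trapped by TMSCl, and the N–Si bond is hydrolysed during the acidic work-up.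

Step 9
Reactants: 14 3-(benzyloxy)-2-(trimethylsilyl)phenyl isopropylcarbamate
Product: 16 3-(benzyloxy)-2-(trimethylsilyl)phenyl trifluoromethanesulfonate, via 3-(benzyloxy)-2-(trimethylsilyl)phenol 15 (not isolated)
Conditions: DBU, Et2NH, MeCN, 40 °C; then PhNTf2, rt
Reagents that add atoms: N-phenylbis(trifluoromethanesulfonimide), O=S(=O)(N(c1ccccc1)S(=O)(=O)C(F)(F)F)C(F)(F)F
Why: E1cB cleavage of the N–H carbamate releases the phenoxide (the isocyanate is trapped by diethylamine as a urea), which is triflated in the same flask by PhNTf2 (O-sulfonylation), conditions that leave the aryl–silicon bond and the benzyl ether intact.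

Step 10
Reactants: 9 (4R)-2-(4,5-dimethoxynaphthalen-1-yl)-4-methyloxetane; 16 3-(benzyloxy)-2-(trimethylsilyl)phenyl trifluoromethanesulfonate
Product: 19 (2R,4S)-5-(benzyloxy)-4-(4,5-dimethoxynaphthalen-1-yl)-2-methyl-3,4-dihydro-2H-chromene, via 3-(benzyloxy)benzyne 17 (not isolated), via oxetanium aryl-anion zwitterion 18 (not isolated)
Conditions: TBAT (2 equiv), toluene, rt to 50 °C; 16 (1.8 equiv) added slowly to 9 (0.3 M); no protic or ethereal co-solvent
Reagents that add atoms: none
Why: Proposed new method: Fluoride removes the trimethylsilyl group and triflate leaves to give aryne 17, whose 3-benzyloxy group distorts the triple bond so that the oxetane oxygen adds at the remote carbon and the aryl anion of zwitterion 18 lies next to the inductively stabilising OBn. The strained O-aryl oxonium then ionises at its benzylic C–O bond, the only one that the 4-methoxy-substituted naphthyl ring can stabilise as a cation, and the aryl anion recombines with that carbon, so the C–O σ bond is replaced by C8a–O1 and C4–C4a. The closest known reaction types are the insertion of arynes into the benzylic C–O bond of aryl epoxides to give 2,3-dihydrobenzofurans and the opening of cyclic ethers by arynes through oxonium zwitterions; a two-atom ring expansion of an oxetane with C–C closure has not been shown. The dihydropyran ring closes by 6-exo-trig attack of the aryl carbanion on the planar benzylic cation inside a tethered ion pair, a stepwise path that is required because a concerted front-side displacement is geometrically impossible. C4 is the only new stereocentre and should be set trans to the C2 methyl by a half-chair transition state with the methyl equatorial and the naphthyl pseudoaxial, away from the peri C5–OBn group, while C2 keeps its R configuration because none of its bonds is broken and both epimers of 9 converge through the planar cation. The step needs regioselective aryne capture (secured by the 3-alkoxy group), cleavage of the benzylic and not the methyl-bearing C–O bond (secured by the donor naphthyl group) and C–C collapse faster than proton transfer to the aryl anion (favoured by the aprotic, non-ethereal medium and the six-membered geometry).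

Step 11
Reactants: 19 (2R,4S)-5-(benzyloxy)-4-(4,5-dimethoxynaphthalen-1-yl)-2-methyl-3,4-dihydro-2H-chromene
Product: 20 Cladonaphchrom A, (2R,4S)-4-(4,5-dimethoxynaphthalen-1-yl)-2-methyl-3,4-dihydro-2H-chromen-5-ol
Conditions: H2 (1 atm), 10% Pd/C, EtOAc–EtOH, rt
Reagents that add atoms: none
Why: Catalytic hydrogenolysis cleaves the benzyl aryl ether only: the ring C–O bond is an alkyl aryl ether and C4 carries no leaving group, so both stereocentres are retained.

Compound list
1 | 1,8-dimethoxynaphthalene | COc1cccc2cccc(OC)c12 | starting material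
2 | 4-bromo-1,8-dimethoxynaphthalene | COc1cccc2c(Br)ccc(OC)c12 | intermediate
3 | ethyl (S)-3-hydroxybutanoate | CCOC(=O)C[C@H](C)O | starting material
4 | (S)-3-hydroxy-N-methoxy-N-methylbutanamide | CON(C)C(=O)C[C@H](C)O | intermediate
5 | (4,5-dimethoxynaphthalen-1-yl)lithium (not isolated) | COc1cccc2c([Li])ccc(OC)c12 | intermediate
6 | (S)-1-(4,5-dimethoxynaphthalen-1-yl)-3-hydroxybutan-1-one | COc1cccc2c(C(=O)C[C@H](C)O)ccc(OC)c12 | intermediate
7 | (S)-4-(4,5-dimethoxynaphthalen-1-yl)-4-oxobutan-2-yl 4-methylbenzenesulfonate | COc1cccc2c(C(=O)C[C@H](C)OS(=O)(=O)c3ccc(C)cc3)ccc(OC)c12 | intermediate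
8 | (2S)-4-(4,5-dimethoxynaphthalen-1-yl)-4-hydroxybutan-2-yl 4-methylbenzenesulfonate, both C4 epimers | COc1cccc2c(C(O)C[C@H](C)OS(=O)(=O)c3ccc(C)cc3)ccc(OC)c12 | intermediate
9 | (4R)-2-(4,5-dimethoxynaphthalen-1-yl)-4-methyloxetane, both C2 epimers | COc1cccc2c(C3C[C@@H](C)O3)ccc(OC)c12 | intermediate
10 | 3-(benzyloxy)phenol | Oc1cccc(OCc2ccccc2)c1 | starting material
11 | 3-(benzyloxy)phenyl isopropylcarbamate | CC(C)NC(=O)Oc1cccc(OCc2ccccc2)c1 | intermediate
12 | 3-(benzyloxy)phenyl N-(tert-butyldimethylsilyl)-N-isopropylcarbamate (not isolated) | CC(C)N(C(=O)Oc1cccc(OCc2ccccc2)c1)[Si](C)(C)C(C)(C)C | intermediate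
13 | 3-(benzyloxy)-2-(trimethylsilyl)phenyl N-(tert-butyldimethylsilyl)-N-isopropylcarbamate (not isolated) | CC(C)N(C(=O)Oc1cccc(OCc2ccccc2)c1[Si](C)(C)C)[Si](C)(C)C(C)(C)C | intermediate
14 | 3-(benzyloxy)-2-(trimethylsilyl)phenyl isopropylcarbamate | CC(C)NC(=O)Oc1cccc(OCc2ccccc2)c1[Si](C)(C)C | intermediate
15 | 3-(benzyloxy)-2-(trimethylsilyl)phenol (not isolated) | Oc1cccc(OCc2ccccc2)c1[Si](C)(C)C | intermediate
16 | 3-(benzyloxy)-2-(trimethylsilyl)phenyl trifluoromethanesulfonate | C[Si](C)(C)c1c(OCc2ccccc2)cccc1OS(=O)(=O)C(F)(F)F | intermediate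
17 | 3-(benzyloxy)benzyne, 1-(benzyloxy)-2,3-didehydrobenzene (not isolated) | C1#CC(OCc2ccccc2)=CC=C1 | intermediate
18 | (4R)-1-[3-(benzyloxy)benzen-2-id-1-yl]-2-(4,5-dimethoxynaphthalen-1-yl)-4-methyloxetan-1-ium, zwitterion (not isolated) | COc1cccc2c(C3C[C@@H](C)[O+]3c3cccc(OCc4ccccc4)[c-]3)ccc(OC)c12 | intermediate
19 | (2R,4S)-5-(benzyloxy)-4-(4,5-dimethoxynaphthalen-1-yl)-2-methyl-3,4-dihydro-2H-chromene | COc1cccc2c([C@@H]3C[C@@H](C)Oc4cccc(OCc5ccccc5)c43)ccc(OC)c12 | intermediate
20 | Cladonaphchrom A, (2R,4S)-4-(4,5-dimethoxynaphthalen-1-yl)-2-methyl-3,4-dihydro-2H-chromen-5-ol | COc1cccc2c([C@@H]3C[C@@H](C)Oc4cccc(O)c43)ccc(OC)c12 | target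

Total step count: 11.
Longest linear sequence: 7 steps (steps 2, 3, 4, 5, 6, 10 and 11, from 3).

Steps most likely to fail

1. Step 10, the aryne insertion. The aryl anion of 18 may take a proton from C3 or from the medium instead of bonding to C4, the oxonium may be opened by an external nucleophile, or the collapse may show poor facial selectivity at C4. The fallback uses known chemistry, sets out from amide 4 and naphthalene 1 and rejoins the route at target 20: the pyran ring is made first and the naphthyl group is attached last by Friedel–Crafts alkylation. 1,3-Bis(benzyloxy)benzene is lithiated at C2 with n-BuLi and acylated with 4 (as its alkoxide, as in step 3) to give (S)-1-[2,6-bis(benzyloxy)phenyl]-3-hydroxybutan-1-one F1. Hydrogenolysis gives (S)-1-(2,6-dihydroxyphenyl)-3-hydroxybutan-1-one F2. Intramolecular Mitsunobu etherification (PPh3, DIAD) closes the ring with inversion to (R)-5-hydroxy-2-methylchroman-4-one F3, and NaBH4 gives (2R)-2-methylchromane-4,5-diol F4. Acid-catalysed ionisation of F4 in the presence of 1 (TsOH, hexafluoroisopropanol) should then alkylate 1 at C4, para to a methoxy group, by axial attack on the chroman-4-yl cation trans to the equatorial methyl, giving 20 without a protecting group.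

2. Step 4, the tosylation. E1cB loss of the new tosylate from ketone 7 may occur while it forms in the presence of the amine base, giving the enone. The fallback sets out from amide 4 and rejoins at 7: the order is reversed so that the sulfonate is installed where no ketone is present. Tosylation of 4 gives (S)-4-[methoxy(methyl)amino]-4-oxobutan-2-yl 4-methylbenzenesulfonate F5, an amide that does not enolise under pyridine. One equivalent of aryllithium 5 at −78 °C, followed by a cold acidic quench, then releases 7 from the tetrahedral adduct under non-basic conditions and without a sacrificial base.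

3. Step 5, the ketone reduction. Base-induced elimination of the tosylate from 7 may compete with hydride delivery. The fallback sets out from hydroxy ketone 6 and rejoins at 8: the ketone is reduced before any sulfonate is present and the two oxygens are told apart by protecting groups. Silylation of 6 (TESCl, imidazole) gives (S)-1-(4,5-dimethoxynaphthalen-1-yl)-3-[(triethylsilyl)oxy]butan-1-one F6. NaBH4 gives (3S)-1-(4,5-dimethoxynaphthalen-1-yl)-3-[(triethylsilyl)oxy]butan-1-ol F7, and benzoylation (BzCl, pyridine, DMAP) gives (3S)-1-(4,5-dimethoxynaphthalen-1-yl)-3-[(triethylsilyl)oxy]butyl benzoate F8. HF·pyridine buffered with pyridine removes the silyl group to give (3S)-1-(4,5-dimethoxynaphthalen-1-yl)-3-hydroxybutyl benzoate F9, and TsCl in pyridine gives (3S)-1-(4,5-dimethoxynaphthalen-1-yl)-3-(tosyloxy)butyl benzoate F10. K2CO3 in methanol then removes the benzoate and delivers 8.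

Further compounds
F1 | step 10 | (S)-1-[2,6-bis(benzyloxy)phenyl]-3-hydroxybutan-1-one | O=C(C[C@H](C)O)c1c(OCc2ccccc2)cccc1OCc1ccccc1
F2 | step 10 | (S)-1-(2,6-dihydroxyphenyl)-3-hydroxybutan-1-one | O=C(C[C@H](C)O)c1c(O)cccc1O
F3 | step 10 | (R)-5-hydroxy-2-methylchroman-4-one | O=C1C[C@@H](C)Oc2cccc(O)c12
F4 | step 10 | (2R)-2-methylchromane-4,5-diol, both C4 epimers | OC1C[C@@H](C)Oc2cccc(O)c12
F5 | step 4 | (S)-4-[methoxy(methyl)amino]-4-oxobutan-2-yl 4-methylbenzenesulfonate | CON(C)C(=O)C[C@H](C)OS(=O)(=O)c1ccc(C)cc1
F6 | step 5 | (S)-1-(4,5-dimethoxynaphthalen-1-yl)-3-[(triethylsilyl)oxy]butan-1-one | COc1cccc2c(C(=O)C[C@H](C)O[Si](CC)(CC)CC)ccc(OC)c12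
F7 | step 5 | (3S)-1-(4,5-dimethoxynaphthalen-1-yl)-3-[(triethylsilyl)oxy]butan-1-ol, both C1 epimers | COc1cccc2c(C(O)C[C@H](C)O[Si](CC)(CC)CC)ccc(OC)c12
F8 | step 5 | (3S)-1-(4,5-dimethoxynaphthalen-1-yl)-3-[(triethylsilyl)oxy]butyl benzoate | COc1cccc2c(C(OC(=O)c3ccccc3)C[C@H](C)O[Si](CC)(CC)CC)ccc(OC)c12
F9 | step 5 | (3S)-1-(4,5-dimethoxynaphthalen-1-yl)-3-hydroxybutyl benzoate | COc1cccc2c(C(OC(=O)c3ccccc3)C[C@H](C)O)ccc(OC)c12
F10 | step 5 | (3S)-1-(4,5-dimethoxynaphthalen-1-yl)-3-(tosyloxy)butyl benzoate | COc1cccc2c(C(OC(=O)c3ccccc3)C[C@H](C)OS(=O)(=O)c3ccc(C)cc3)ccc(OC)c12
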